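The hydroxylated ring of the target (C1–OH, Br on C2 and C4, ether oxygen on C6) is traced back to a saturated cyclohexanone ring, so the diaryl ether C–O bond can be made as a simple alkyl aryl ether by SN2 chemistry. The key step uses bromine both as oxidant and as electrophile. It strips four hydrogens from the ketone ring of racemic 2-(2,4-dibromo-6-methoxyphenoxy)cyclohexan-1-one to give the phenol, and it installs the two C–Br bonds ortho and para to the new OH, where the free hydroxyl directs them. The methoxy ring arrives complete, with both bromines and the OMe in place, from 2,4-dibromo-6-methoxyphenol.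

Key step: step 2

Assumption: the target has no stereocentre and no configurationally stable axis, so the compound asked for is the single achiral structure. Compound 4 is used as the racemate because its only stereocentre is erased in step 2.

In the short names below, "aryloxy" means 2,4-dibromo-6-methoxyphenoxy. Primed locants refer to the methoxy ring (C1' bears the ether oxygen). Unprimed locants in step 2 use the target numbering of the phenol ring (C1–OH, C2–Br, C4–Br, C6–OAr).

Step 1
Reactants: 1 2-chlorocyclohexanone (racemic); 2 2,4-dibromo-6-methoxyphenol
Product: 4 2-(2,4-dibromo-6-methoxyphenoxy)cyclohexan-1-one (racemic), via 2-iodocyclohexanone 3 (not isolated)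
Conditions: 1 (1.2 equiv), K2CO3 (2 equiv), KI (0.1 equiv), DMF, 50 °C
Reagents that add atoms: none
Why: Williamson ether synthesis (SN2 at the carbonyl-activated secondary carbon, speeded by Finkelstein exchange to iodo ketone 3), in which the weakly basic, O-nucleophilic phenoxide of 2 under carbonate should substitute without Favorskii rearrangement; the new C2 stereocentre forms racemic, which is immaterial because step 2 erases it.

Step 2
Reactants: 4 2-(2,4-dibromo-6-methoxyphenoxy)cyclohexan-1-one (racemic)
Product: 11 2,4-dibromo-6-(2,4-dibromo-6-methoxyphenoxy)phenol (target), via 2-bromo-2-aryloxycyclohexanone 5 (not isolated), via 2-aryloxycyclohex-2-enone 6 (not isolated), via 6-bromo-2-aryloxycyclohex-2-enone 7 (not isolated), via 2-aryloxycyclohexa-2,5-dienone 8 (not isolated), via 2-aryloxyphenol 9 (not isolated), via 4-bromo-2-aryloxyphenol 10 (not isolated)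
Conditions: Br2 (4.1 equiv, added dropwise), glacial AcOH, HBr/AcOH (cat.), 65 °C, N2 sweep to a scrubber; then aq NaHSO3, 20 °C
Reagents that add atoms: bromine, BrBr
Why: Acid-catalysed enolisation of 4 toward the aryloxy-bearing carbon and bromination should give the α-bromo ether 5, which loses HBr to enone 6; α'-bromination (7) and a second loss of HBr give the cross-conjugated dienone 8, which tautomerises to phenol 9. Phenol 9 is then brominated by electrophilic aromatic substitution para (10) and then ortho to the OH to reach 11, so that four Br2 are consumed and six HBr released overall. The closest known reaction type is the halogenative dehydrogenation of cyclohexanones and cyclohexenones to halophenols with Br2, NBS or CuBr2, followed by ordinary phenol bromination. No ring is closed and no stereocentre is created; the racemic ether-bearing carbon of 4 simply becomes aromatic C6. The step needs bromine only at C2 and C4: the free OH is the strongest donor on that ring, whereas the ether oxygen, shared with an electron-poor dibromoaryl ring, directs weakly, and the methoxy ring offers only C3' (flanked by two Br) and C5', both deactivated by its two bromines, while the Br2 charge is held at the amount the balanced equation requires. If bromination and elimination occur in another order (for example with the α'-bromine carried through aromatisation to become the C2 bromine), the same four Br2 are used and the same product should result, and the bisulfite quench returns any bromodienone to the phenol.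

Compound list
1 | 2-chlorocyclohexanone (racemic) | O=C1CCCCC1Cl | starting material
2 | 2,4-dibromo-6-methoxyphenol | COc1cc(Br)cc(Br)c1O | starting material
3 | 2-iodocyclohexanone (racemic, not isolated) | O=C1CCCCC1I | intermediate
4 | 2-(2,4-dibromo-6-methoxyphenoxy)cyclohexan-1-one (racemic) | COc1cc(Br)cc(Br)c1OC1CCCCC1=O | intermediate
5 | 2-bromo-2-(2,4-dibromo-6-methoxyphenoxy)cyclohexan-1-one (racemic, not isolated) | COc1cc(Br)cc(Br)c1OC1(Br)CCCCC1=O | intermediate
6 | 2-(2,4-dibromo-6-methoxyphenoxy)cyclohex-2-en-1-one (not isolated) | COc1cc(Br)cc(Br)c1OC1=CCCCC1=O | intermediate
7 | 6-bromo-2-(2,4-dibromo-6-methoxyphenoxy)cyclohex-2-en-1-one (racemic, not isolated) | COc1cc(Br)cc(Br)c1OC1=CCCC(Br)C1=O | intermediate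
8 | 2-(2,4-dibromo-6-methoxyphenoxy)cyclohexa-2,5-dien-1-one (not isolated) | COc1cc(Br)cc(Br)c1OC1=CCC=CC1=O | intermediate
9 | 2-(2,4-dibromo-6-methoxyphenoxy)phenol (not isolated) | COc1cc(Br)cc(Br)c1Oc1ccccc1O | intermediate
10 | 4-bromo-2-(2,4-dibromo-6-methoxyphenoxy)phenol (not isolated) | COc1cc(Br)cc(Br)c1Oc1cc(Br)ccc1O | intermediate
11 | 2,4-dibromo-6-(2,4-dibromo-6-methoxyphenoxy)phenol (achiral) | COc1cc(Br)cc(Br)c1Oc1cc(Br)cc(Br)c1O | target

Total step count: 2
Longest linear sequence: 2

Steps most likely to fail (the route has only two steps, so both are ranked):

1. Step 2. Several processes could spoil it: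
- ionisation of the α-bromo ether stage, with loss of the aryloxy group if moisture is present;
- addition of Br2 across the enol-ether double bond of the enone stage, which would leave bromine meta to the OH;
- bromination running on into the methoxy ring at 65 °C;
- O-demethylation by accumulated HBr.

Fallback: the fallback sets out from compound 2, passes through compound 9 (now isolated) and rejoins the route at compound 11. The oxidation level of the second ring is bought ready-made instead of being created with bromine. SNAr of the potassium salt of 2 on 2-fluorobenzaldehyde (K2CO3, DMF, 120 °C) should give 2-(2,4-dibromo-6-methoxyphenoxy)benzaldehyde F1. Baeyer–Villiger (Dakin-type) oxidation with mCPBA in CH2Cl2 should give 2-(2,4-dibromo-6-methoxyphenoxy)phenyl formate F2, and aqueous NaOH in THF should release phenol 9. Only the mild last phase of step 2 then remains: Br2 (2.05 equiv), AcOH, 15 °C, placing bromine para and ortho to the OH to give 11.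

2. Step 1. The di-ortho-substituted, weakly nucleophilic phenoxide may substitute slowly, so that base-induced self-condensation, elimination or Favorskii-type consumption of the halo ketone competes.

Fallback: the fallback sets out from compound 2 and returns at compound 4. Anti SN2 opening of cyclohexene oxide by the phenoxide of 2 (K2CO3, DMF, 110 °C) should give racemic trans-2-(2,4-dibromo-6-methoxyphenoxy)cyclohexan-1-ol F3. Dess–Martin oxidation (CH2Cl2, 20 °C) should then give ketone 4, with no α-halo ketone involved.

Further compounds
F1 | step 2 | 2-(2,4-dibromo-6-methoxyphenoxy)benzaldehyde | COc1cc(Br)cc(Br)c1Oc1ccccc1C=O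
F2 | step 2 | 2-(2,4-dibromo-6-methoxyphenoxy)phenyl formate | COc1cc(Br)cc(Br)c1Oc1ccccc1OC=O
F3 | step 1 | trans-2-(2,4-dibromo-6-methoxyphenoxy)cyclohexan-1-ol (racemate; (1R,2R) enantiomer drawn) | COc1cc(Br)cc(Br)c1O[C@@H]1CCCC[C@H]1O
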